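**Retrosynthetic overview**
- The target is the bis(benzyl ether) 12 after hydrogenolysis. Ring B (the saturated ring of the tetralin) is closed last, by acid-mediated Friedel–Crafts attack of the symmetric syringyl ring on a benzylic cation (C1–C8a bond, trans,trans).
- The cation precursor is an open-chain triol, obtained by LiAlH4 reduction of the trans aldol adduct of an (S)-β-benzyl-γ-butyrolactone with O-benzylvanillin.
- Key step: the lactone comes from enantioselective Baeyer–Villiger O-insertion into a prochiral 3-benzylcyclobutanone. The C–O bond made there survives as the C3–CH2–OH bond of the target, and the step sets C3.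
- The cyclobutanone comes from dichloroketene [2+2] cycloaddition and dechlorination on O-benzyl methoxyeugenol.
- Ring order: cyclobutanone (temporary), then γ-butyrolactone (temporary), then ring B; both aromatic rings are bought.

Assumption: the sense of induction of the new catalyst in step 3 is not known beforehand, so the catalyst antipode that gives (S)-7 is used (both are equally accessible); tetralin numbering with C1 as the aryl-bearing carbon is used for the target, which is (1R,2S,3S), trans,trans.

**Step 1**
Reactants: 1 4-allyl-2,6-dimethoxyphenol (methoxyeugenol)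
Product: 2 5-allyl-2-(benzyloxy)-1,3-dimethoxybenzene
Conditions: BnBr (1.1 equiv), K2CO3, DMF, 60 °C
Reagents that add atoms: benzyl bromide, BrCc1ccccc1
Why: Williamson ether synthesis on the phenoxide protects the phenol against acylation by 3 and against the base of step 4; no stereocentre is involved.

**Step 2**
Reactants: 2 5-allyl-2-(benzyloxy)-1,3-dimethoxybenzene; 3 trichloroacetyl chloride
Product: 6 3-(4-benzyloxy-3,5-dimethoxybenzyl)cyclobutan-1-one, via dichloroketene 4 (not isolated), via dichlorocyclobutanone 5 (not isolated)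
Conditions: 3, Zn(Cu), Et2O–DME, sonication, 20–35 °C; filter, concentrate; Zn, AcOH, rt to 50 °C
Reagents that add atoms: none
Why: thermal ketene–alkene [2+2] cycloaddition places the carbonyl carbon on the terminal CH2, and Zn/AcOH reductive dechlorination of the crude adduct gives the mirror-symmetric (prochiral) cyclobutanone, so no stereocentre is carried forward.

**Step 3**
Reactants: 6 3-(4-benzyloxy-3,5-dimethoxybenzyl)cyclobutan-1-one
Product: 7 (S)-4-(4-benzyloxy-3,5-dimethoxybenzyl)dihydrofuran-2(3H)-one
Conditions: IDPi Brønsted acid (2 mol %) of the appropriate hand, Me3SiOOSiMe3 (1.3 equiv), CH2Cl2–toluene, −78 to −60 °C; aq. Na2S2O3/NaHCO3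
Reagents that add atoms: bis(trimethylsilyl) peroxide, C[Si](C)(C)OO[Si](C)(C)C
Why: Proposed new method: a confined C2-symmetric imidodiphosphorimidate (two 3,3′-bis[3,5-bis(trifluoromethyl)phenyl]-BINOL units, N-triflyl groups on both phosphorus atoms) is silylated in the flask by the peroxide to a silylium-type Lewis acid that O-silylates the cyclobutanone; the silyl peroxide adds to give a silylated Criegee adduct held as a contact ion pair inside the chiral anion, where only one of the two enantiotopic ring CH2 groups can lie antiperiplanar to the O–O bond and migrate, so the new C–O bond and the C4 stereocentre (C3 of the target) are set together with loss of (Me3Si)2O; the closest known reaction types are the achiral Me3SiOTf-catalysed Baeyer–Villiger oxidation with bis(trimethylsilyl) peroxide and the chiral phosphoric acid-catalysed Baeyer–Villiger desymmetrisation of 3-substituted cyclobutanones with H2O2.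

**Step 4**
Reactants: 7 (S)-4-(4-benzyloxy-3,5-dimethoxybenzyl)dihydrofuran-2(3H)-one; 8 4-(benzyloxy)-3-methoxybenzaldehyde (O-benzylvanillin)
Product: 10 (3R,4S)-3-[(4-benzyloxy-3-methoxyphenyl)(hydroxy)methyl]-4-(4-benzyloxy-3,5-dimethoxybenzyl)dihydrofuran-2(3H)-one (both carbinol epimers), via lithium enolate 9 (not isolated)
Conditions: LiN(iPr)2 (1.1 equiv), THF, −78 °C; 8, −78 °C, 1 h; AcOH quench at −78 °C
Reagents that add atoms: none
Why: aldol addition of the lithium lactone enolate to the non-enolisable aldehyde occurs anti to the C4 benzyl group and sets C3 trans by substrate control; the carbinol centre forms as a mixture, which is harmless because it becomes a planar cation in step 5.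

**Step 5**
Reactants: 10 (3R,4S)-3-[(4-benzyloxy-3-methoxyphenyl)(hydroxy)methyl]-4-(4-benzyloxy-3,5-dimethoxybenzyl)dihydrofuran-2(3H)-one
Product: 12 [(1R,2S,3S)-7-(benzyloxy)-1-(4-benzyloxy-3-methoxyphenyl)-6,8-dimethoxy-1,2,3,4-tetrahydronaphthalene-2,3-diyl]dimethanol, via triol 11 (not isolated)
Conditions: LiAlH4, THF, 0 °C to rt; NaOH/H2O work-up, solvent change; TFA (3 equiv), CH2Cl2, 0 °C to rt; K2CO3, MeOH to cleave any trifluoroacetates
Reagents that add atoms: none
Why: hydride reduction of the lactone leaves both stereocentres untouched, then acid ionises the p-benzyloxybenzylic alcohol and an intramolecular Friedel–Crafts alkylation ortho/para to the two methoxy groups closes ring B through a chair-like transition state (both CH2OH groups equatorial, C2–H eclipsing the cation to minimise allylic strain), which sets C1 trans to C2; any tetrahydrofuran formed by O-capture re-ionises and funnels to the carbocycle.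

**Step 6**
Reactants: 12 [(1R,2S,3S)-7-(benzyloxy)-1-(4-benzyloxy-3-methoxyphenyl)-6,8-dimethoxy-1,2,3,4-tetrahydronaphthalene-2,3-diyl]dimethanol
Product: 13 (6S,7S,8R)-8-(4-hydroxy-3-methoxyphenyl)-6,7-bis(hydroxymethyl)-1,3-dimethoxy-5,6,7,8-tetrahydronaphthalen-2-ol (the target)
Conditions: H2 (1 atm), 10% Pd/C, EtOAc–MeOH, rt
Reagents that add atoms: none
Why: catalytic hydrogenolysis cleaves the two aryl benzyl ethers and touches no stereocentre.

**Compound list**
1 | 4-allyl-2,6-dimethoxyphenol (methoxyeugenol) | C=CCc1cc(OC)c(O)c(OC)c1 | starting material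
2 | 5-allyl-2-(benzyloxy)-1,3-dimethoxybenzene | C=CCc1cc(OC)c(OCc2ccccc2)c(OC)c1 | intermediate
3 | trichloroacetyl chloride | ClC(Cl)(Cl)C(Cl)=O | starting material
4 | dichloroketene | ClC(Cl)=C=O | intermediate (not isolated)
5 | 2,2-dichloro-3-(4-benzyloxy-3,5-dimethoxybenzyl)cyclobutan-1-one (racemic) | O=C1CC(Cc2cc(OC)c(OCc3ccccc3)c(OC)c2)C1(Cl)Cl | intermediate (not isolated)
6 | 3-(4-benzyloxy-3,5-dimethoxybenzyl)cyclobutan-1-one (achiral) | O=C1CC(Cc2cc(OC)c(OCc3ccccc3)c(OC)c2)C1 | intermediate
7 | (S)-4-(4-benzyloxy-3,5-dimethoxybenzyl)dihydrofuran-2(3H)-one | O=C1C[C@H](Cc2cc(OC)c(OCc3ccccc3)c(OC)c2)CO1 | intermediate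
8 | 4-(benzyloxy)-3-methoxybenzaldehyde (O-benzylvanillin) | O=Cc1ccc(OCc2ccccc2)c(OC)c1 | starting material
9 | lithium (S)-4-(4-benzyloxy-3,5-dimethoxybenzyl)-4,5-dihydrofuran-2-olate | [Li+].[O-]C1=C[C@H](Cc2cc(OC)c(OCc3ccccc3)c(OC)c2)CO1 | intermediate (not isolated)
10 | (3R,4S)-3-[(4-benzyloxy-3-methoxyphenyl)(hydroxy)methyl]-4-(4-benzyloxy-3,5-dimethoxybenzyl)dihydrofuran-2(3H)-one (carbinol epimers) | O=C1OC[C@@H](Cc2cc(OC)c(OCc3ccccc3)c(OC)c2)[C@@H]1C(O)c1ccc(OCc2ccccc2)c(OC)c1 | intermediate
11 | (2S,3S)-2-[(4-benzyloxy-3-methoxyphenyl)(hydroxy)methyl]-3-(4-benzyloxy-3,5-dimethoxybenzyl)butane-1,4-diol (carbinol epimers) | COc1cc(C(O)[C@H](CO)[C@@H](CO)Cc2cc(OC)c(OCc3ccccc3)c(OC)c2)ccc1OCc1ccccc1 | intermediate (not isolated)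
12 | [(1R,2S,3S)-7-(benzyloxy)-1-(4-benzyloxy-3-methoxyphenyl)-6,8-dimethoxy-1,2,3,4-tetrahydronaphthalene-2,3-diyl]dimethanol | COc1cc([C@@H]2c3c(cc(OC)c(OCc4ccccc4)c3OC)C[C@H](CO)[C@H]2CO)ccc1OCc1ccccc1 | intermediate
13 | (6S,7S,8R)-8-(4-hydroxy-3-methoxyphenyl)-6,7-bis(hydroxymethyl)-1,3-dimethoxy-5,6,7,8-tetrahydronaphthalen-2-ol | COc1cc([C@@H]2c3c(cc(OC)c(O)c3OC)C[C@H](CO)[C@H]2CO)ccc1O | target

**Step count and risks**
Total step count: 6. Steps 2 and 5 each combine two operations without isolating the intermediate, so there are eight chemical operations in all.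
Longest linear sequence: 6 steps (1 to 13); the route is linear, and 3 and 8 are purchased.

The three steps most likely to fail:

Step 3 (the new Baeyer–Villiger desymmetrisation). The level and sense of enantioinduction are untested, and the silylated peroxide could hydroxylate the electron-rich trialkoxyarene instead of attacking the ketone. The enantiomeric excess is checked by chiral HPLC and can be upgraded by crystallising 7 or 12. The fallback uses known chemistry, sets out from 6 and comes back at 7; it sets the same stereocentre by enantiotopic C–H removal instead of O-insertion. Deprotonation of 6 with the chiral base LiN[CH(CH3)Ph]2 (the antipode that leads to the S series) in THF at −100 °C with Me3SiCl as internal trap gives the silyl enol ether (S)-{[3-(4-benzyloxy-3,5-dimethoxybenzyl)cyclobut-1-en-1-yl]oxy}trimethylsilane F1. Ozonolysis (O3, CH2Cl2–MeOH, −78 °C, stopped at the first excess of ozone) followed by NaBH4 gives (S)-3-(4-benzyloxy-3,5-dimethoxybenzyl)-4-hydroxybutanoic acid F2, which closes to 7 on acidification (TsOH, toluene).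

Step 5 (reduction and ring B closure). The open-chain cation may be trapped persistently as the tetrahydrofuran or as trifluoroacetates, the peri-methoxy group may erode the C1 selectivity, and partial debenzylation is possible. The fallback sets out from 10 and comes back at 12, with ring B closed before the reduction. Treating 10 with TFA in CH2Cl2 cyclises the cation while C2 and C3 are locked trans in the lactone and no free primary alcohol is present, giving the aryltetralin lactone (3aS,9R,9aS)-7-(benzyloxy)-9-(4-benzyloxy-3-methoxyphenyl)-6,8-dimethoxy-3a,4,9,9a-tetrahydronaphtho[2,3-c]furan-1(3H)-one F3. LiAlH4 in THF then reduces F3 to 12. The C1 configuration of F3 must be confirmed by NOE, because the rigid lactone forces the pendant aryl group against the peri-methoxy group.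

Step 2 (dichloroketene cycloaddition and dechlorination). The ketene may oligomerise faster than it adds to the monosubstituted alkene, and ZnCl2 may damage the benzyl ether. The fallback sets out from 2 and comes back at 6, using a keteniminium salt as the two-carbon partner so that no chlorinated intermediate or zinc is involved. N,N-dimethylacetamide, Tf2O and 2,4,6-collidine in ClCH2CH2Cl at reflux with 2 give the cyclobutaniminium salt N-[3-(4-benzyloxy-3,5-dimethoxybenzyl)cyclobutylidene]-N-methylmethanaminium trifluoromethanesulfonate F4, which aqueous NaHCO3 hydrolyses to 6.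

**Further compounds**
F1 | step 3 | (S)-{[3-(4-benzyloxy-3,5-dimethoxybenzyl)cyclobut-1-en-1-yl]oxy}trimethylsilane | C[Si](C)(C)OC1=C[C@@H](Cc2cc(OC)c(OCc3ccccc3)c(OC)c2)C1
F2 | step 3 | (S)-3-(4-benzyloxy-3,5-dimethoxybenzyl)-4-hydroxybutanoic acid | OC(=O)C[C@H](Cc1cc(OC)c(OCc2ccccc2)c(OC)c1)CO
F3 | step 5 | (3aS,9R,9aS)-7-(benzyloxy)-9-(4-benzyloxy-3-methoxyphenyl)-6,8-dimethoxy-3a,4,9,9a-tetrahydronaphtho[2,3-c]furan-1(3H)-one | O=C1OC[C@H]2Cc3cc(OC)c(OCc4ccccc4)c(OC)c3[C@@H](c3ccc(OCc4ccccc4)c(OC)c3)[C@H]12
F4 | step 2 | N-[3-(4-benzyloxy-3,5-dimethoxybenzyl)cyclobutylidene]-N-methylmethanaminium trifluoromethanesulfonate | C[N+](C)=C1CC(Cc2cc(OC)c(OCc3ccccc3)c(OC)c2)C1.[O-]S(=O)(=O)C(F)(F)F
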